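**Plan**

- Retrosynthesis: the two phenols are masked as benzyl ethers and the C3 and C4 methyls are traced back to acyl groups. The oxolane is then cut at C2–C3 and C4–C5 into a 1,3-dipole ArCH=O(+)–CH(−)Ar and an (E)-butenedioyl unit.
- Forward: the oxolane, the only ring that is built, arises in one (3+2) cycloaddition of a carbonyl ylide (from a 2,3-diaryloxirane by C–C scission) with a fumaroyl bis-sultam. The two acyl groups are then taken down to methyl and the phenols are freed.
- Enabling feature: the ring O1–C2(aryl)–C3(Me)–C4(Me)–C5(aryl) with cis aryls and trans methyls is the one relative configuration that a mirror-symmetric W-shaped ylide and an E-alkene can give.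
- Stereochemistry: C2/C5 cis comes from the ylide shape and C3/C4 trans from the alkene geometry. The absolute configuration (2S,3S,4S,5R) comes from the alkene face selected by two (2R)-bornane-10,2-sultam auxiliaries; no stereocentre is touched afterwards.

Key step: step 5

Assumption: in the uncatalysed cycloaddition the (2R)-sultams are taken to expose the Re face of each fumaroyl carbon, the sense usual for uncatalysed additions to N-enoyl (2R)-sultams; this sense is recalled, not verified here. Racemic compounds are drawn as one enantiomer.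

**Route**

Step 1
Reactants: 1 syringaldehyde; 2 benzyl bromide
Product: 3 4-(benzyloxy)-3,5-dimethoxybenzaldehyde
Conditions: K2CO3, DMF, 60 °C
Reagents that add atoms: none
Why: Williamson ether synthesis; the acidic para-formyl phenoxide is O-alkylated by the benzylic bromide in an SN2 reaction, and no stereocentre is involved.

Step 2
Reactants: 3 4-(benzyloxy)-3,5-dimethoxybenzaldehyde (two molecules)
Product: 4 (E)-1,2-bis[4-(benzyloxy)-3,5-dimethoxyphenyl]ethene
Conditions: TiCl4, Zn, THF, reflux; then 3, reflux
Reagents that add atoms: none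
Why: McMurry reductive coupling of an aromatic aldehyde on low-valent titanium should give the E-stilbene through a titanium pinacolate, aryl benzyl and methyl ethers being inert to it; the alkene geometry is of no consequence because it is erased in step 5.

Step 3
Reactants: 4 (E)-1,2-bis[4-(benzyloxy)-3,5-dimethoxyphenyl]ethene
Product: 5 racemic trans-2,3-bis[4-(benzyloxy)-3,5-dimethoxyphenyl]oxirane
Conditions: dimethyldioxirane (acetone solution), CH2Cl2, 0 °C
Reagents that add atoms: dimethyldioxirane, CC1(C)OO1
Why: Dioxirane epoxidation is a concerted, stereospecific oxygen transfer under neutral conditions, so the acid-labile electron-rich stilbene oxide should survive; the E-alkene gives the trans-oxirane as a racemate whose two centres are erased in step 5.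

Step 4
Reactants: 6 fumaryl chloride; 7 (2R)-bornane-10,2-sultam (two molecules)
Product: 9 N,N'-fumaroylbis[(2R)-bornane-10,2-sultam], via sodium sultamide 8 (not isolated)
Conditions: NaH, toluene, 0 °C to rt; then 6, rt
Reagents that add atoms: none
Why: N-acylation of the sodium sulfonamide by the diacid chloride (addition–elimination) gives the C2-symmetric bis-imide with the E geometry retained; it is chosen because the imide is a stronger dipolarophile and carries a stronger uncatalysed facial bias than ester auxiliaries.

Step 5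
Reactants: 5 racemic trans-2,3-bis[4-(benzyloxy)-3,5-dimethoxyphenyl]oxirane; 9 N,N'-fumaroylbis[(2R)-bornane-10,2-sultam]
Product: 11 (2S,3S,4S,5R)-2,5-bis[4-(benzyloxy)-3,5-dimethoxyphenyl]oxolane-3,4-dicarbonyl bis[(2R)-bornane-10,2-sultam] imide, via carbonyl ylide 10 (not isolated)
Conditions: 2,4,6-triphenylpyrylium tetrafluoroborate (5 mol%), blue LEDs (about 450 nm), degassed CH2Cl2, rt
Reagents that add atoms: none
Why: The excited pyrylium salt oxidises the electron-rich oxirane 5 to its radical cation, whose C–C bond breaks, and back electron transfer should deliver the planar W-shaped (exo,exo) carbonyl ylide 10 whatever the oxirane configuration; 10 then adds to the electron-poor alkene of 9 in a concerted suprafacial (4π+2π) 1,3-dipolar cycloaddition. The closest known reaction type is the photosensitised electron-transfer opening of 2,3-diaryloxiranes to carbonyl ylides and their (3+2) cycloaddition with fumarates, maleimides and acetylenedicarboxylates. The oxolane ring closes by this intermolecular (3+2) cycloaddition, the bonds C2–C3 and C4–C5 being formed together across one face of each partner. C2 and C5 are set cis by the W geometry of the ylide (both aryl groups exo), and C3 and C4 are set trans because the E geometry of the fumaroyl unit is carried over suprafacially; as the ylide is mirror-symmetric, the alkene face alone fixes the absolute configuration of all four centres. The step needs attack on the Re face of both alkene carbons, and the two homochiral (2R)-sultams, related by the C2 axis of 9 and therefore shielding the same Si,Si face, are there to secure it. Any minor adduct is a diastereomer of 11 and should be removable by crystallisation or chromatography.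

Step 6
Reactants: 11 bis-sultam cycloadduct
Product: 12 [(2S,3R,4R,5R)-2,5-bis[4-(benzyloxy)-3,5-dimethoxyphenyl]oxolane-3,4-diyl]dimethanol
Conditions: LiAlH4, THF, 0 °C to rt
Reagents that add atoms: none
Why: Reductive cleavage of N-acyl sultams by hydride (addition–elimination, then reduction of the aldehyde) should give both primary alcohols and release the auxiliary, fast enough at 0 °C that C3 and C4 do not epimerise; benzyl ethers and the oxolane are inert.

Step 7
Reactants: 12 diol
Product: 13 [(2S,3R,4R,5R)-2,5-bis[4-(benzyloxy)-3,5-dimethoxyphenyl]oxolane-3,4-diyl]dimethanediyl bis(methanesulfonate)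
Conditions: MsCl, Et3N, CH2Cl2, 0 °C
Reagents that add atoms: methanesulfonyl chloride, CS(=O)(=O)Cl
Why: Sulfonylation of primary alcohols is fast and leaves the ring centres untouched; the trans arrangement of the two arms disfavours cyclisation to a fused ether.

Step 8
Reactants: 13 bis(methanesulfonate)
Product: 14 (2S,3S,4S,5R)-2,5-bis[4-(benzyloxy)-3,5-dimethoxyphenyl]-3,4-dimethyloxolane
Conditions: LiBHEt3, THF, 0 °C to rt
Reagents that add atoms: none
Why: SN2 displacement of primary sulfonates by the strongly nucleophilic triethylborohydride converts each CH2OMs into CH3; the reacting carbons are not stereocentres, so the ring configuration is kept.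

Step 9
Reactants: 14 dibenzyl ether
Product: 15 4,4'-[(2S,3S,4S,5R)-3,4-dimethyloxolane-2,5-diyl]bis(2,6-dimethoxyphenol) (target)
Conditions: H2 (1 atm), Pd/C, EtOAc, rt
Reagents that add atoms: none
Why: Catalytic hydrogenolysis of aryl benzyl ethers on palladium is much faster than cleavage of the ring benzylic C–O bonds in a non-acidic solvent at atmospheric pressure, so stopping after uptake of two equivalents should free both phenols without touching the four stereocentres.

**Compound list**

1 | syringaldehyde (4-hydroxy-3,5-dimethoxybenzaldehyde) | COc1cc(C=O)cc(OC)c1O | starting material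
2 | benzyl bromide | BrCc1ccccc1 | starting material
3 | 4-(benzyloxy)-3,5-dimethoxybenzaldehyde | COc1cc(C=O)cc(OC)c1OCc1ccccc1 | intermediate
4 | (E)-1,2-bis[4-(benzyloxy)-3,5-dimethoxyphenyl]ethene | COc1cc(/C=C/c2cc(OC)c(OCc3ccccc3)c(OC)c2)cc(OC)c1OCc1ccccc1 | intermediate
5 | racemic trans-(2R*,3R*)-2,3-bis[4-(benzyloxy)-3,5-dimethoxyphenyl]oxirane | COc1cc([C@H]2O[C@@H]2c2cc(OC)c(OCc3ccccc3)c(OC)c2)cc(OC)c1OCc1ccccc1 | intermediate
6 | fumaryl chloride | O=C(Cl)/C=C/C(=O)Cl | starting material
7 | (2R)-bornane-10,2-sultam, the (−)-camphorsultam from (1S)-(+)-camphor-10-sulfonic acid | N1[C@@H]2C[C@H]3CC[C@]2(CS1(=O)=O)C3(C)C | starting material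
8 | sodium salt of sultam 7 (not isolated) | [Na+].[N-]1[C@@H]2C[C@H]3CC[C@]2(CS1(=O)=O)C3(C)C | intermediate
9 | N,N'-fumaroylbis[(2R)-bornane-10,2-sultam] | O=C(/C=C/C(=O)N1[C@@H]2C[C@H]3CC[C@]2(CS1(=O)=O)C3(C)C)N1[C@@H]2C[C@H]3CC[C@]2(CS1(=O)=O)C3(C)C | intermediate
10 | W-shaped (exo,exo) carbonyl ylide ArCH=O(+)–CH(−)Ar, Ar = 4-benzyloxy-3,5-dimethoxyphenyl (not isolated) | COc1cc(/C=[O+]/[CH-]c2cc(OC)c(OCc3ccccc3)c(OC)c2)cc(OC)c1OCc1ccccc1 | intermediate
11 | (2S,3S,4S,5R)-2,5-bis[4-(benzyloxy)-3,5-dimethoxyphenyl]oxolane-3,4-dicarbonyl bis[(2R)-bornane-10,2-sultam] imide (aryls cis, acyl groups trans, C3 acyl trans to the C2 aryl) | COc1cc([C@H]2O[C@@H](c3cc(OC)c(OCc4ccccc4)c(OC)c3)[C@@H](C(=O)N3[C@@H]4C[C@H]5CC[C@]4(CS3(=O)=O)C5(C)C)[C@@H]2C(=O)N2[C@@H]3C[C@H]4CC[C@]3(CS2(=O)=O)C4(C)C)cc(OC)c1OCc1ccccc1 | intermediate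
12 | [(2S,3R,4R,5R)-2,5-bis[4-(benzyloxy)-3,5-dimethoxyphenyl]oxolane-3,4-diyl]dimethanol | COc1cc([C@H]2O[C@@H](c3cc(OC)c(OCc4ccccc4)c(OC)c3)[C@@H](CO)[C@@H]2CO)cc(OC)c1OCc1ccccc1 | intermediate
13 | bis(methanesulfonate) of diol 12, (2S,3R,4R,5R) | COc1cc([C@H]2O[C@@H](c3cc(OC)c(OCc4ccccc4)c(OC)c3)[C@@H](COS(C)(=O)=O)[C@@H]2COS(C)(=O)=O)cc(OC)c1OCc1ccccc1 | intermediate
14 | (2S,3S,4S,5R)-2,5-bis[4-(benzyloxy)-3,5-dimethoxyphenyl]-3,4-dimethyloxolane | COc1cc([C@H]2O[C@@H](c3cc(OC)c(OCc4ccccc4)c(OC)c3)[C@@H](C)[C@@H]2C)cc(OC)c1OCc1ccccc1 | intermediate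
15 | 4,4'-[(2S,3S,4S,5R)-3,4-dimethyloxolane-2,5-diyl]bis(2,6-dimethoxyphenol) | COc1cc([C@H]2O[C@@H](c3cc(OC)c(O)c(OC)c3)[C@@H](C)[C@@H]2C)cc(OC)c1O | target

**Step count**

Total: 9 steps. Longest linear sequence: 8 steps (steps 1, 2, 3, 5, 6, 7, 8, 9 from syringaldehyde); step 4 is a one-step side branch.

**Steps most likely to fail**

Step 5. The discrimination between the two faces of the fumaroyl unit by the sultams may be weak or reversed, and some ylide may react through a sickle-shaped geometry to give 2,5-trans adducts. The fallback sets the absolute configuration by resolution instead of auxiliary control. Setting out from oxirane 5, the same photocatalysed cycloaddition is run with commercial dimethyl fumarate and should give racemic dimethyl (2S*,3S*,4S*,5R*)-2,5-bis[4-(benzyloxy)-3,5-dimethoxyphenyl]oxolane-3,4-dicarboxylate F1. LiAlH4 in THF then reduces it to racemic [2,5-bis[4-(benzyloxy)-3,5-dimethoxyphenyl]oxolane-3,4-diyl]dimethanol F2. This is resolved by preparative chromatography on a cellulose tris(3,5-dimethylphenylcarbamate) stationary phase, and the (2S,3R,4R,5R) enantiomer is diol 12, where the route is rejoined.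

Step 8. The hydride may attack sulfur instead of carbon and return the alcohol, or the second displacement at the beta-branched carbon may stall. The fallback replaces the polar reduction by a radical one. Setting out from diol 12, Appel iodination (I2, PPh3, imidazole, toluene) should give (2S,3S,4S,5R)-2,5-bis[4-(benzyloxy)-3,5-dimethoxyphenyl]-3,4-bis(iodomethyl)oxolane F3. Bu3SnH with AIBN in toluene at 80 °C then removes both iodine atoms by a radical chain and comes back to the route at 14.

Step 3. The electron-rich oxirane may rearrange to a carbonyl compound (Meinwald type) or be oxidised further during epoxidation and isolation, and the stilbene may dissolve poorly. The fallback builds the oxirane by C–C bond formation under basic, non-oxidising conditions, which also bypasses step 2. Setting out from aldehyde 3, the sequence is: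
- NaBH4 in MeOH gives (4-benzyloxy-3,5-dimethoxyphenyl)methanol F4.
- SOCl2 in CH2Cl2 gives 4-benzyloxy-3,5-dimethoxybenzyl chloride F5.
- Tetrahydrothiophene in MeCN gives 1-(4-benzyloxy-3,5-dimethoxybenzyl)tetrahydrothiophenium chloride F6.
- Aqueous NaOH in CH2Cl2 deprotonates F6 to the benzylic sulfonium ylide F7, which adds to a second equivalent of 3 and closes to oxirane 5 (sulfonium ylide epoxidation).

A cis/trans mixture is acceptable here because the oxirane configuration is erased in step 5.

**Further compounds**

F1 | step 5 | racemic dimethyl (2S*,3S*,4S*,5R*)-2,5-bis[4-(benzyloxy)-3,5-dimethoxyphenyl]oxolane-3,4-dicarboxylate | COc1cc([C@H]2O[C@@H](c3cc(OC)c(OCc4ccccc4)c(OC)c3)[C@@H](C(=O)OC)[C@@H]2C(=O)OC)cc(OC)c1OCc1ccccc1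
F2 | step 5 | racemic [(2S*,3R*,4R*,5R*)-2,5-bis[4-(benzyloxy)-3,5-dimethoxyphenyl]oxolane-3,4-diyl]dimethanol (racemate of 12) | COc1cc([C@H]2O[C@@H](c3cc(OC)c(OCc4ccccc4)c(OC)c3)[C@@H](CO)[C@@H]2CO)cc(OC)c1OCc1ccccc1
F3 | step 8 | (2S,3S,4S,5R)-2,5-bis[4-(benzyloxy)-3,5-dimethoxyphenyl]-3,4-bis(iodomethyl)oxolane | COc1cc([C@H]2O[C@@H](c3cc(OC)c(OCc4ccccc4)c(OC)c3)[C@@H](CI)[C@@H]2CI)cc(OC)c1OCc1ccccc1
F4 | step 3 | (4-benzyloxy-3,5-dimethoxyphenyl)methanol | COc1cc(CO)cc(OC)c1OCc1ccccc1
F5 | step 3 | 4-benzyloxy-3,5-dimethoxybenzyl chloride | COc1cc(CCl)cc(OC)c1OCc1ccccc1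
F6 | step 3 | 1-(4-benzyloxy-3,5-dimethoxybenzyl)tetrahydrothiophenium chloride | COc1cc(C[S+]2CCCC2)cc(OC)c1OCc1ccccc1.[Cl-]
F7 | step 3 | (4-benzyloxy-3,5-dimethoxyphenyl)methylide of tetrahydrothiophenium (sulfonium ylide, not isolated) | COc1cc([CH-][S+]2CCCC2)cc(OC)c1OCc1ccccc1
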